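# Total synthesis of sargachromanol C

**Retrosynthetic overview**
1. The last step removes an aryl TIPS ether. Before that, an sp3–sp2 Suzuki coupling joins a C2–CH2CH2–[B] chain (from hydroboration of a 2-vinylchromane) to an (E)-vinyl iodide that already carries the (R)-allylic alcohol and the prenyl terminus.
2. The vinyl iodide comes from: cross-metathesis of an allyl group with 2-methyl-2-butene to give the prenyl terminus; Brown asymmetric allylation of an E-enal; stabilised-ylide Wittig olefination; and Negishi methylalumination–iodination of pent-4-yn-1-ol.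
3. The only ring, the chromane, is formed before any chain is attached. A new Pd-catalysed enantioconvergent intramolecular etherification of a racemic tertiary allylic bis-carbonate builds the quaternary C2 stereocentre. The aryl ring comes from methylhydroquinone by ortho-formylation, then chain extension to a tertiary allylic alcohol.

**Assumptions**
- TIPSCl silylates the less hindered OH of methylhydroquinone.
- The pinene enantiomer named below is the one I expect to give the (2R,9R) target. The descriptor for the 2-vinylchromane intermediate is (S) only because the vinyl group outranks C3 in CIP priority.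
- Compound numbers run in order of first appearance in Steps 1–14. Catalysts and H2 are not numbered.

---

**Step 1**
Reactants: 1 2-methylbenzene-1,4-diol (methylhydroquinone); 2 triisopropylsilyl chloride (TIPSCl)
Product: 3 2-methyl-4-(triisopropylsilyloxy)phenol
Conditions: TIPSCl (1.0 equiv), imidazole, CH2Cl2, 0 °C → rt
Reagents that add atoms: TIPSCl, CC(C)[Si](Cl)(C(C)C)C(C)C
Why: The bulky silyl chloride selectively protects the OH that is not ortho to the methyl group (selective silylation). This leaves the hindered OH free to become the ring oxygen.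

**Step 2**
Reactants: 3; 4 paraformaldehyde
Product: 5 2-hydroxy-3-methyl-5-(triisopropylsilyloxy)benzaldehyde
Conditions: MgCl2, Et3N, (CH2O)n, MeCN, reflux
Reagents that add atoms: paraformaldehyde, C=O
Why: Casnati–Skattebøl ortho-formylation proceeds through a magnesium phenoxide template. Only one ortho position is free (the other carries the methyl group) and the para position is blocked, so it is regiospecific.

**Step 3**
Reactants: 5; 6 1-(triphenylphosphoranylidene)propan-2-one
Product: 7 (E)-4-[2-hydroxy-3-methyl-5-(TIPSO)phenyl]but-3-en-2-one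
Conditions: toluene, 80 °C
Reagents that add atoms: Ph3P=CHC(O)CH3, CC(=O)C=P(c1ccccc1)(c1ccccc1)c1ccccc1
Why: A stabilised-ylide Wittig olefination gives the E-enone and leaves the free phenol and the aryl silyl ether untouched.

**Step 4**
Reactants: 7; H2
Product: 8 4-[2-hydroxy-3-methyl-5-(TIPSO)phenyl]butan-2-one
Conditions: H2 (1 atm), 10% Pd/C, EtOAc, rt
Reagents that add atoms: none (hydrogen only)
Why: Chemoselective hydrogenation of the conjugated C=C; the aryl TIPS ether and the ketone are unaffected.

**Step 5**
Reactants: 8; 9 vinylmagnesium bromide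
Product: 10 rac-5-[2-hydroxy-3-methyl-5-(TIPSO)phenyl]-3-methylpent-1-en-3-ol
Conditions: CeCl3 (anhydrous), vinylMgBr (3.5 equiv), THF, −78 → 0 °C
Reagents that add atoms: vinylMgBr, C=C[Mg]Br
Why: The organocerium 1,2-addition suppresses enolisation of the methyl ketone, and the extra equivalents cover the phenol. The new carbinol stereocentre is racemic and is erased by ionisation in Step 7, so it does not matter.

**Step 6**
Reactants: 10; 11 methyl chloroformate
Product: 12 rac-bis(methyl carbonate): 5-[2-(methoxycarbonyloxy)-3-methyl-5-(TIPSO)phenyl]-3-methylpent-1-en-3-yl methyl carbonate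
Conditions: n-BuLi (2.2 equiv), THF, −78 °C; then ClCO2Me (3 equiv), −78 °C → rt
Reagents that add atoms: methyl chloroformate, COC(=O)Cl
Why: Acylation of the lithium phenoxide and the lithium tertiary alkoxide. The aryl carbonate is a masked phenoxide that is released in Step 7.

**Step 7**
Reactants: 12
Product: 13 (2S)-2-ethenyl-2,8-dimethyl-6-(triisopropylsilyloxy)chromane
Conditions: Pd2(dba)3·CHCl3 (2.5 mol%), enantiopure Trost DACH-phenyl ligand (7.5 mol%) of the sense that gives (S)-13, CH2Cl2, 23 °C (by-products CO2 and dimethyl carbonate)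
Reagents that add atoms: none
Why: Proposed new method: Pd(0) ionises the tertiary allylic carbonate to a 1,1-disubstituted π-allyl. Fast η3–η1–η3 interconversion at the CH2 terminus makes the racemic substrate converge. Decarboxylation releases MeO⁻, which cleaves the aryl methyl carbonate in situ and gives the phenoxide without external base. The phenoxide then attacks the tertiary terminus in a 6-exo closure (the 8-membered attack at the CH2 terminus is disfavoured). The chiral ligand controls the face of attack and sets the quaternary C–O stereocentre. The closest known reactions are Trost Pd-AAA/DYKAT and intramolecular Tsuji–Trost etherification to 2-vinylchromans (tertiary-ether, quaternary-centre version not known to me).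

**Step 8**
Reactants: 14 pent-4-yn-1-ol; 15 trimethylaluminium; 16 iodine
Product: 17 (E)-5-iodo-4-methylpent-4-en-1-ol
Conditions: Cp2ZrCl2 (20 mol%), AlMe3 (3 equiv), ClCH2CH2Cl, 0 °C → rt; then I2, THF, −30 °C
Reagents that add atoms: AlMe3, C[Al](C)C; I2, II
Why: Negishi Zr-catalysed syn-methylalumination of the terminal alkyne, then iodinolysis, gives the E-trisubstituted vinyl iodide. The free OH is tolerated.

**Step 9**
Reactants: 17
Product: 18 (E)-5-iodo-4-methylpent-4-enal
Conditions: Dess–Martin periodinane, NaHCO3, CH2Cl2, 0 °C → rt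
Reagents that add atoms: none
Why: Mild oxidation of the primary alcohol; the vinyl iodide survives.

**Step 10**
Reactants: 18; 19 2-(triphenylphosphoranylidene)propanal
Product: 20 (2E,6E)-7-iodo-2,6-dimethylhepta-2,6-dienal
Conditions: toluene, 80 °C
Reagents that add atoms: Ph3P=C(CH3)CHO, CC(C=O)=P(c1ccccc1)(c1ccccc1)c1ccccc1
Why: Stabilised-ylide Wittig olefination of an aldehyde gives the α-methyl enal with high E selectivity, which is the E-trisubstituted alkene next to the future carbinol.

**Step 11**
Reactants: 20; 21 B-allyldiisopinocampheylborane from (−)-α-pinene, (+)-Ipc2B(allyl)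
Product: 22 (4R,5E,9E)-10-iodo-5,9-dimethyldeca-1,5,9-trien-4-ol
Conditions: Et2O, −78 °C, 3 h; then NaOH, H2O2, 0 °C → rt
Reagents that add atoms: (+)-Ipc2B-allyl, C=CCB(C1CC2CC(C2(C)C)C1C)C1CC2CC(C2(C)C)C1C (Ipc from (−)-α-pinene)
Why: Brown asymmetric allylboration proceeds through a closed chair transition state. The reagent attacks the Re face of the enal and sets the (R) carbinol (allylboration of an α,β-unsaturated aldehyde).

**Step 12**
Reactants: 22; 23 2-methylbut-2-ene
Product: 24 (5R,6E,10E)-11-iodo-2,6,10-trimethylundeca-2,6,10-trien-5-ol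
Conditions: Hoveyda–Grubbs II (5 mol%), 2-methylbut-2-ene (20 equiv), CH2Cl2, 40 °C
Reagents that add atoms: 2-methylbut-2-ene, CC=C(C)C
Why: Olefin cross-metathesis converts the terminal alkene to the prenyl terminus. It is much faster than reaction of the hindered trisubstituted alkenes or the vinyl iodide, and the carbinol stereocentre is not touched.

**Step 13**
Reactants: 13; 25 9-BBN; 24
Product: 26 TIPS ether of sargachromanol C
Conditions: 13 + 9-BBN (1.2 equiv), THF, rt, 3 h; then 24 (0.8 equiv), PdCl2(dppf)·CH2Cl2, AsPh3, Cs2CO3, THF/DMF/H2O, rt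
Reagents that add atoms: none (boron is lost)
Why: 9-BBN hydroborates only the unhindered vinyl group, giving the primary alkylborane, and a Johnson–Suzuki B-alkyl coupling then joins it to the vinyl iodide with retention of E geometry. The quaternary C2 stereocentre is not involved.

**Step 14**
Reactants: 26
Product: 27 sargachromanol C
Conditions: TBAF (1.5 equiv), AcOH (buffer), THF, 0 °C, 30 min
Reagents that add atoms: none
Why: Fluoride desilylation of the aryl TIPS ether is mild enough to leave the allylic alcohol and the three trisubstituted alkenes intact.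

---

**Compound list**

| No. | Name | SMILES | Role |
|---|---|---|---|
| 1 | 2-methylbenzene-1,4-diol | Cc1cc(O)ccc1O | starting material |
| 2 | triisopropylsilyl chloride | CC(C)[Si](Cl)(C(C)C)C(C)C | starting material |
| 3 | 2-methyl-4-(TIPSO)phenol | Cc1cc(O[Si](C(C)C)(C(C)C)C(C)C)ccc1O | intermediate |
| 4 | paraformaldehyde | C=O | starting material |
| 5 | 2-hydroxy-3-methyl-5-(TIPSO)benzaldehyde | O=Cc1cc(O[Si](C(C)C)(C(C)C)C(C)C)cc(C)c1O | intermediate |
| 6 | 1-(triphenylphosphoranylidene)propan-2-one | CC(=O)C=P(c1ccccc1)(c1ccccc1)c1ccccc1 | starting material |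
| 7 | (E)-4-[2-hydroxy-3-methyl-5-(TIPSO)phenyl]but-3-en-2-one | CC(=O)/C=C/c1cc(O[Si](C(C)C)(C(C)C)C(C)C)cc(C)c1O | intermediate |
| 8 | 4-[2-hydroxy-3-methyl-5-(TIPSO)phenyl]butan-2-one | CC(=O)CCc1cc(O[Si](C(C)C)(C(C)C)C(C)C)cc(C)c1O | intermediate |
| 9 | vinylmagnesium bromide | C=C[Mg]Br | starting material |
| 10 | rac-5-[2-hydroxy-3-methyl-5-(TIPSO)phenyl]-3-methylpent-1-en-3-ol | C=CC(C)(O)CCc1cc(O[Si](C(C)C)(C(C)C)C(C)C)cc(C)c1O | intermediate |
| 11 | methyl chloroformate | COC(=O)Cl | starting material |
| 12 | rac-bis(methyl carbonate) of 10 | C=CC(C)(OC(=O)OC)CCc1cc(O[Si](C(C)C)(C(C)C)C(C)C)cc(C)c1OC(=O)OC | intermediate |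
| 13 | (2S)-2-ethenyl-2,8-dimethyl-6-(TIPSO)chromane | C=C[C@]1(C)CCc2cc(O[Si](C(C)C)(C(C)C)C(C)C)cc(C)c2O1 | intermediate |
| 14 | pent-4-yn-1-ol | C#CCCCO | starting material |
| 15 | trimethylaluminium | C[Al](C)C | starting material |
| 16 | iodine | II | starting material |
| 17 | (E)-5-iodo-4-methylpent-4-en-1-ol | OCCC/C(C)=C/I | intermediate |
| 18 | (E)-5-iodo-4-methylpent-4-enal | O=CCC/C(C)=C/I | intermediate |
| 19 | 2-(triphenylphosphoranylidene)propanal | CC(C=O)=P(c1ccccc1)(c1ccccc1)c1ccccc1 | starting material |
| 20 | (2E,6E)-7-iodo-2,6-dimethylhepta-2,6-dienal | O=C/C(C)=C/CC/C(C)=C/I | intermediate |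
| 21 | (+)-B-allyldiisopinocampheylborane (from (−)-α-pinene), Ipc stereochemistry not drawn | C=CCB(C1CC2CC(C2(C)C)C1C)C1CC2CC(C2(C)C)C1C | starting material |
| 22 | (4R,5E,9E)-10-iodo-5,9-dimethyldeca-1,5,9-trien-4-ol | C=CC[C@@H](O)/C(C)=C/CC/C(C)=C/I | intermediate |
| 23 | 2-methylbut-2-ene | CC=C(C)C | starting material |
| 24 | (5R,6E,10E)-11-iodo-2,6,10-trimethylundeca-2,6,10-trien-5-ol | CC(C)=CC[C@@H](O)/C(C)=C/CC/C(C)=C/I | intermediate |
| 25 | 9-borabicyclo[3.3.1]nonane (9-BBN) | B1C2CCCC1CCC2 | starting material |
| 26 | TIPS ether of sargachromanol C | CC(C)=CC[C@@H](O)/C(C)=C/CC/C(C)=C/CC[C@]1(C)CCc2cc(O[Si](C(C)C)(C(C)C)C(C)C)cc(C)c2O1 | intermediate |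
| 27 | sargachromanol C, (2R)-2,8-dimethyl-2-[(3E,7E,9R)-9-hydroxy-4,8,12-trimethyltrideca-3,7,11-trien-1-yl]chroman-6-ol | CC(C)=CC[C@@H](O)/C(C)=C/CC/C(C)=C/CC[C@]1(C)CCc2cc(O)cc(C)c2O1 | target |

---

**Totals**
- Total steps: 14.
- Longest linear sequence: 9 steps (Steps 1–7, 13, 14, counted from methylhydroquinone).
- The other branch, from pent-4-yn-1-ol, is 5 steps (Steps 8–12) before it joins at Step 13.

**Three steps most likely to fail**
1. **Step 7 (proposed new Pd etherification).** Ionisation of a tertiary carbonate can give 1,3-diene by elimination. Methoxide can also trap the π-allyl intermolecularly, and ee at the quaternary centre is unproven.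
   - Fallback: make racemic 13 by acid-promoted SN1 cyclisation of tertiary allylic alcohol 10 (p-TsOH, CH2Cl2), then isolate (S)-13 by preparative chiral SFC/HPLC. This is resolution, not asymmetric catalysis.
2. **Step 11 (Brown allylation).** The facial sense I assigned to the (+)-Ipc reagent may be wrong, and the α-methyl enal may give only moderate ee.
   - Fallback: allylate 20 with allylMgBr to give racemic 22, then perform a Sharpless kinetic resolution (Ti(OiPr)4, L-(+)-DIPT, TBHP). The (S) allylic alcohol epoxidises faster, leaving (R)-22.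
3. **Step 13 (hydroboration/Suzuki on a polyene with a free OH).** Hydroboration may be incomplete, or coupling may be sluggish because of the neopentyl-like chromane.
   - Fallback: change the coupling partner. Do hydroboration–oxidation of 13 to the primary alcohol, then Appel iodination to the alkyl iodide. Convert that to the alkylzinc (t-BuLi, then ZnBr2) and run a Pd-catalysed Negishi coupling with 24.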